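## Analysis of the target

- Target 14 is a fully substituted oxolane (ring E: O1, C2 to C5; these locants are kept for all intermediates). It carries a 4-hydroxyphenyl ring (ring B) on C2, a 2,4-dihydroxybenzoyl group (carbonyl carbon C1', ring A) on C3, a 4-hydroxybenzyl group (CH2 = C6, ring D) on C4 and a 2,4-dihydroxyphenyl ring (ring C) on C5.
- All four ring carbons are stereocentres, (2S,3S,4S,5S). Every neighbouring pair of substituents is trans, so 14 is the least crowded of the eight possible diastereomers.
- Three of the four centres are labile. C3 is alpha to the ketone. C2 can open by retro-oxa-Michael reaction (O1 is beta to C1'=O) or through the para-quinone methide of ring B. C5 can ionise with the help of ring C. Only C4 cannot be corrected once it is set.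
- The plan exploits a hidden symmetry in the chain C1'(=O)–C3–C4–C5(–O1). Its two ends carry the same ring type (A and C), and C3 and C4 carry one-carbon arms (C2 and C6) with the same ring type (B and D).
- If the O1–C2 bond is deleted and C5 is raised to the ketone level, the 3,4-trans oxolane becomes an achiral (R,S)-2,3-dibenzyl-1,4-diaryl-1,4-diketone. This is the meso alpha,alpha' dimer of a single dihydrochalcone.
- The hard points are the C3–C4 bond between two tertiary carbons inside a dissonant 1,4-dioxygen pattern, the absolute configuration at C4, and telling apart two halves that differ only in oxidation level.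
- The sensitive groups are the six phenols, the beta-alkoxy ketone and the two electron-rich benzylic C–O bonds. They rule out strong acid, late strong oxidants and forcing hydrogenolysis.

## Retrosynthetic reasoning

**14 to 13.** The six phenolic oxygens are masked as benzyl ethers, and these six O–C bonds are cut last. Benzyl is the one group that should survive hydroxide, enolate oxidation, hydride reduction, silylation and a palladium-mediated dehydrogenation. It also leaves under neutral conditions, which the beta-alkoxy ketone and the benzylic ring bonds of 14 require.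

**13 to 12.** The ring is opened at O1–C2 and not at O1–C5. This cut is a retro-oxa-Michael reaction and exposes hydroxy enone 12, in which C2 and C3 are planar. Two stereocentres then need no reagent control. The forward closure is reversible, so C2 and C3 are placed by the fixed centres C4 and C5 and end in the all-trans sink. A cut at O1–C5 would demand an acid-driven closure with two competing benzylic cations.

**12 to 9 (through 11 and 10).** The C2=C3 double bond is traced back to the saturated ketone 9. Compound 9 holds one ketone with a single alpha C–H bond (C3–H), so the enol derivative 10 can form at one site only. The forward dehydrogenation must remove a hydrogen from C2 and leave C4–H alone.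

**9 to 7.** The C5–H bond is removed, which raises C5 to the ketone level and reveals the meso diketone 7. All chirality of the target is thus traced to one choice between two enantiotopic carbonyl groups. The forward reaction is a catalyst-controlled mono-reduction. It must pick the carbonyl next to the (S)-configured alpha carbon and fixes the absolute configuration at C3, C4 and C5 together.

**7 to 4 (through 6 and 5).** The C3–C4 bond is cut. It is the only bond of the skeleton whose cleavage gives two identical fragments, and it is also the bond that creates the dissonant 1,4-dioxygen pattern. An oxidative union of two alpha carbons of the same ketone 4 solves both problems and doubles a C15 monomer to the full C30 skeleton. The forward reaction must couple at carbon, spare the alkoxyarenes and deliver the meso relative configuration. C3 and C4 are epimerisable in 7, so this last demand can be met after the bond is made.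

**4 to 3 to 1 and 2.** The saturated chain of 4 comes from chalcone 3 by selective saturation of the C=C bond. Chalcone 3 comes from the aldol condensation of ketone 1 with aldehyde 2. Both are simple aromatic building blocks that already carry the protecting groups.

## Alternatives that were turned down

**Alternative 1:** This is the textbook plan.
- *Disconnection.* It cuts O1–C5 (benzylic cycloetherification) and C2–C3 (aldol) and sets C4 with a chiral auxiliary.
- *Forward key step.* An auxiliary-controlled alkylation of a 3-arylpropanoyl imide and a reduction lead to lactone A1. An aldol addition of A1 to 2, opening of the lactone by an aryl metal reagent, oxidation of the freed C5 carbinol and a second aryl metal addition give keto diol A2. Its acid-induced cyclisation closes the ring.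
- *Reason for rejection.* The plan installs rings A and C in two separate operations although they are the same arene. It needs attachment and removal of the auxiliary, two redox corrections at C5 and differentiated protection of two benzylic alcohols, and should run well beyond twelve steps. It spends reagent control on C2, C3 and C5, which the structure corrects by itself. The final acid step has two competing benzylic cations next to a beta-hydroxy ketone that is prone to retro-aldol cleavage and dehydration.

**Alternative 2:**
- *Disconnection.* It cuts O1–C5 and C2–C3 in a Lewis-acid-promoted (3+2) annulation of aldehyde 2 with donor–acceptor cyclopropane A3. The donor is ring C on C5, the acceptor is the aroyl group on C3, and C4 is a spectator.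
- *Forward key step.* The C3–C5 bond opens to a benzylic cation and an enolate. This pair takes up the C=O bond of 2 and closes the oxolane with all four substituents in place. C4 is not touched, so a later equilibration to the all-trans isomer would be safe.
- *Reason for rejection.* The cost moves into the precursor. A3 needs an enantioselective intermolecular cyclopropanation of an unactivated 1,2-disubstituted alkene, or an ylide addition to a gamma-aryl enone. Control of C4 is weak in both, and each partner needs several steps of its own, so A3 alone is as long as the whole chosen route. A single ketone is also a weak acceptor, the annulation is kinetically 2,5-cis selective, and nothing in the plan uses the identity of rings A/C and B/D.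

**Alternative 3:**
- *Disconnection.* It cuts C3–C4 and O1–C5 in a radical–polar (3+2) union of two derivatives of the same chalcone 3.
- *Forward key step.* Photoreductive opening of the enantioenriched (2S,3R)-epoxide A4 at its alpha C–O bond gives an alpha-keto radical with a C2 alkoxide. The radical adds to C4 of enol silane A5. After oxidation of the adduct radical, the alkoxide closes on C5 to give silyl ketal A6, which would be reduced ionically at C5.
- *Reason for rejection.* The absolute configuration is stored only in C2, the centre most prone to retro-aldol cleavage and benzylic ionisation. C4 would be fixed only in the hydride capture of equilibrating oxocarbenium ions. Kinetic protonation and hydride delivery anti to the C3 substituent favour the 3,4-cis series, and the later equilibration would turn this into the wrong enantiomer. The electron-rich aryl ketone of A4 is hard to reduce, A4 is acid-labile, and the step count is no lower than that of the chosen route.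

Key step: step 3

Assumption: ketone 1 and aldehyde 2 are taken as catalogue compounds that are bought as their benzyl ethers.

## Steps

Step 1
Reactants: 1 1-[2,4-bis(benzyloxy)phenyl]ethan-1-one; 2 4-(benzyloxy)benzaldehyde
Product: 3 (E)-1-[2,4-bis(benzyloxy)phenyl]-3-[4-(benzyloxy)phenyl]prop-2-en-1-one
Conditions: KOH (0.5 equiv), EtOH–THF, rt
Reagents that add atoms: none
Why: Claisen–Schmidt condensation: only 1 can enolise and only 2 is a reactive acceptor, and E1cB loss of water gives the conjugated (E)-enone. Aryl benzyl ethers are inert to hydroxide.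

Step 2
Reactants: 3 (E)-1-[2,4-bis(benzyloxy)phenyl]-3-[4-(benzyloxy)phenyl]prop-2-en-1-one
Product: 4 1-[2,4-bis(benzyloxy)phenyl]-3-[4-(benzyloxy)phenyl]propan-1-one
Conditions: H2 (1 atm), 10% Pd/C, Ph2S (0.01 equiv), EtOAc, rt
Reagents that add atoms: none
Why: Catalytic hydrogenation over sulfide-poisoned Pd/C: the poison suppresses hydrogenolysis of the aryl benzyl ethers and reduction of the aryl ketone, so only the conjugated C=C bond should take up hydrogen.

Step 3
Reactants: 4 1-[2,4-bis(benzyloxy)phenyl]-3-[4-(benzyloxy)phenyl]propan-1-one (two molecules)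
Product: 7 meso-(2R,3S)-2,3-bis[4-(benzyloxy)benzyl]-1,4-bis[2,4-bis(benzyloxy)phenyl]butane-1,4-dione, via lithium enolate 5 (not isolated), via diketone diastereomer mixture 6 (not isolated)
Conditions: LiN(iPr)2 (LDA, 1.05 equiv), THF, −78 °C; CuCl2 (1.1 equiv), DMF, −78 °C to rt; aqueous NH4Cl work-up; then NaOEt (0.2 equiv), EtOH–toluene, 60 °C to rt, crystallisation
Reagents that add atoms: none
Why: LiN(iPr)2 converts 4 into the (Z)-lithium enolate 5, which CuCl2 oxidises in a single-electron step (divalent to monovalent copper) to an alpha-keto radical or its copper enolate; combination of two such units, or of one with a second enolate followed by a second oxidation, forms the C3–C4 bond. The closest known reaction type is the copper-mediated oxidative homocoupling of aryl alkyl ketone enolates, the standard entry to 2,3-dialkyl-1,4-diaryl-1,4-diketones. No ring is closed; the step joins two identical C15 chains at their alpha carbons and so delivers all thirty skeletal carbons, all four aryl rings in their final places and the dissonant 1,4-dioxygen pattern C1'–C3–C4–C5 from an achiral monomer. The new stereocentres C3 and C4 are not controlled in the bond formation, which should give 6 as a mixture of the dl pair and the meso form. Both centres are alpha to aryl ketones, so catalytic NaOEt interconverts the isomers, and the centrosymmetric, less soluble meso isomer 7 is expected to leave the equilibrium by crystallisation (crystallisation-induced diastereomer transformation), which funnels the mixture into the one relative configuration that maps onto the 3,4-trans oxolane. The step needs chemoselective oxidation of the enolate beside six alkoxyarene rings and a single site of coupling: the enolate is oxidised at a far lower potential than any of the arenes, and 4 has only one enolisable position. A slight excess of base over ketone and of oxidant over enolate limits proton return and further oxidation of 7.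

Step 4
Reactants: 7 meso-(2R,3S)-2,3-bis[4-(benzyloxy)benzyl]-1,4-bis[2,4-bis(benzyloxy)phenyl]butane-1,4-dione
Product: 9 (2R,3S,4S)-2,3-bis[4-(benzyloxy)benzyl]-1,4-bis[2,4-bis(benzyloxy)phenyl]-4-hydroxybutan-1-one, via alkoxyborane 8 (not isolated)
Conditions: Me-CBS oxazaborolidine (0.2 equiv, whichever enantiomer gives 9), BH3·SMe2 (1.0 equiv), toluene–THF, −20 °C, slow addition of 7; then MeOH
Reagents that add atoms: none
Why: Corey–Bakshi–Shibata reduction used as an enantiotopic-group-selective reduction of a meso diketone: the catalyst of the appropriate handedness gives the (S)-carbinol of an aryl ketone, and this sense coincides with Felkin–Anh attack only at the carbonyl next to the (S)-configured alpha carbon, which becomes C5 while its neighbour becomes C4. The Felkin–Anh product has the relative configuration that corresponds to the 4,5-trans oxolane. The other carbonyl is a mismatched case and should react slowly, which secures mono-reduction and the absolute configuration at C3, C4 and C5 in one event.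

Step 5
Reactants: 9 (2R,3S,4S)-2,3-bis[4-(benzyloxy)benzyl]-1,4-bis[2,4-bis(benzyloxy)phenyl]-4-hydroxybutan-1-one
Product: 10 {[(3S,4S)-2,3-bis[4-(benzyloxy)benzyl]-1,4-bis[2,4-bis(benzyloxy)phenyl]but-1-ene-1,4-diyl]bis(oxy)}bis(trimethylsilane) (E/Z mixture at the enol double bond)
Conditions: TMSOTf (3 equiv), Et3N (6 equiv), CH2Cl2, 0 °C to rt; non-aqueous work-up, used without chromatography
Reagents that add atoms: trimethylsilyl trifluoromethanesulfonate, C[Si](C)(C)OS(=O)(=O)C(F)(F)F
Why: Soft enolisation and O-silylation with a silyl triflate and a tertiary amine: the hydroxyl group is capped first and the single remaining alpha C–H bond (C3–H) is then removed, so the enol silane can form at one site only. Excess Et3N keeps the medium free of acid and the C5–O bond intact; C3 becomes planar, C4 and C5 are untouched.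

Step 6
Reactants: 10 {[(3S,4S)-2,3-bis[4-(benzyloxy)benzyl]-1,4-bis[2,4-bis(benzyloxy)phenyl]but-1-ene-1,4-diyl]bis(oxy)}bis(trimethylsilane)
Product: 13 [2,4-bis(benzyloxy)phenyl]{(2S,3S,4S,5S)-4-[4-(benzyloxy)benzyl]-5-[2,4-bis(benzyloxy)phenyl]-2-[4-(benzyloxy)phenyl]oxolan-3-yl}methanone, via enone silyl ether 11 (not isolated), via hydroxy enone 12 (not isolated)
Conditions: Pd(OAc)2 (1.1 equiv), MeCN–CH2Cl2, rt; filtration through Celite, evaporation; then K2CO3 (0.3 equiv), MeOH–THF, rt
Reagents that add atoms: none
Why: Saegusa–Ito oxidation: the palladium enolate formed from 10 and Pd(OAc)2 loses the accessible benzylic hydrogen at C2 by beta-hydride elimination and gives the conjugated chalcone-type enone 11 rather than the tetrasubstituted C3=C4 alkene, so C4 is kept. Methanolysis of the silyl ether frees the C5 hydroxyl group of 12, which adds to C2 in a base-mediated 5-endo-trig oxa-Michael reaction of the kind known for homoallylic alkoxides and alpha-substituted electron-poor alkenes. Ring closure and enolisation are reversible under K2CO3, so C2 and C3 are set under thermodynamic control by the fixed centres C4 and C5 and should settle in the all-trans arrangement of 13.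

Step 7
Reactants: 13 [2,4-bis(benzyloxy)phenyl]{(2S,3S,4S,5S)-4-[4-(benzyloxy)benzyl]-5-[2,4-bis(benzyloxy)phenyl]-2-[4-(benzyloxy)phenyl]oxolan-3-yl}methanone
Product: 14 (2,4-dihydroxyphenyl)[(2S,3S,4S,5S)-5-(2,4-dihydroxyphenyl)-4-(4-hydroxybenzyl)-2-(4-hydroxyphenyl)oxolan-3-yl]methanone (CNP0181717.2)
Conditions: H2 (1 atm), 10% Pd/C, EtOAc–MeOH, rt, stopped after uptake of six equivalents
Reagents that add atoms: none
Why: Hydrogenolysis of aryl benzyl ethers over Pd/C under neutral conditions: these six unhindered O–CH2Ph bonds should be cleaved faster than the hindered ring C–O bonds, and the hydrogen-bonded 2-hydroxyaryl ketone resists reduction. No stereocentre is touched.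

## Compound list

1 | 1-[2,4-bis(benzyloxy)phenyl]ethan-1-one | CC(=O)c1ccc(OCc2ccccc2)cc1OCc1ccccc1 | starting material
2 | 4-(benzyloxy)benzaldehyde | O=Cc1ccc(OCc2ccccc2)cc1 | starting material
3 | (E)-1-[2,4-bis(benzyloxy)phenyl]-3-[4-(benzyloxy)phenyl]prop-2-en-1-one | O=C(/C=C/c1ccc(OCc2ccccc2)cc1)c1ccc(OCc2ccccc2)cc1OCc1ccccc1 | intermediate
4 | 1-[2,4-bis(benzyloxy)phenyl]-3-[4-(benzyloxy)phenyl]propan-1-one | O=C(CCc1ccc(OCc2ccccc2)cc1)c1ccc(OCc2ccccc2)cc1OCc1ccccc1 | intermediate
5 | lithium (Z)-enolate of 4 | [Li+].[O-]/C(=C\Cc1ccc(OCc2ccccc2)cc1)c1ccc(OCc2ccccc2)cc1OCc1ccccc1 | intermediate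
6 | 2,3-bis[4-(benzyloxy)benzyl]-1,4-bis[2,4-bis(benzyloxy)phenyl]butane-1,4-dione, mixture of dl pair and meso form | O=C(c1ccc(OCc2ccccc2)cc1OCc1ccccc1)C(Cc1ccc(OCc2ccccc2)cc1)C(Cc1ccc(OCc2ccccc2)cc1)C(=O)c1ccc(OCc2ccccc2)cc1OCc1ccccc1 | intermediate
7 | meso-(2R,3S)-2,3-bis[4-(benzyloxy)benzyl]-1,4-bis[2,4-bis(benzyloxy)phenyl]butane-1,4-dione | O=C(c1ccc(OCc2ccccc2)cc1OCc1ccccc1)[C@H](Cc1ccc(OCc2ccccc2)cc1)[C@H](Cc1ccc(OCc2ccccc2)cc1)C(=O)c1ccc(OCc2ccccc2)cc1OCc1ccccc1 | intermediate
8 | alkoxyborane (O-boranyl derivative of 9) | O=C(c1ccc(OCc2ccccc2)cc1OCc1ccccc1)[C@H](Cc1ccc(OCc2ccccc2)cc1)[C@H](Cc1ccc(OCc2ccccc2)cc1)[C@@H](c1ccc(OCc2ccccc2)cc1OCc1ccccc1)OB | intermediate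
9 | (2R,3S,4S)-2,3-bis[4-(benzyloxy)benzyl]-1,4-bis[2,4-bis(benzyloxy)phenyl]-4-hydroxybutan-1-one | O=C(c1ccc(OCc2ccccc2)cc1OCc1ccccc1)[C@H](Cc1ccc(OCc2ccccc2)cc1)[C@H](Cc1ccc(OCc2ccccc2)cc1)[C@@H](c1ccc(OCc2ccccc2)cc1OCc1ccccc1)O | intermediate
10 | {[(3S,4S)-2,3-bis[4-(benzyloxy)benzyl]-1,4-bis[2,4-bis(benzyloxy)phenyl]but-1-ene-1,4-diyl]bis(oxy)}bis(trimethylsilane), E/Z mixture | C[Si](C)(C)OC(c1ccc(OCc2ccccc2)cc1OCc1ccccc1)=C(Cc1ccc(OCc2ccccc2)cc1)[C@H](Cc1ccc(OCc2ccccc2)cc1)[C@@H](c1ccc(OCc2ccccc2)cc1OCc1ccccc1)O[Si](C)(C)C | intermediate
11 | (E,3S,4S)-3-[4-(benzyloxy)benzyl]-2-[4-(benzyloxy)benzylidene]-1,4-bis[2,4-bis(benzyloxy)phenyl]-4-(trimethylsilyloxy)butan-1-one | O=C(c1ccc(OCc2ccccc2)cc1OCc1ccccc1)/C(=C/c1ccc(OCc2ccccc2)cc1)[C@H](Cc1ccc(OCc2ccccc2)cc1)[C@@H](c1ccc(OCc2ccccc2)cc1OCc1ccccc1)O[Si](C)(C)C | intermediate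
12 | (E,3S,4S)-3-[4-(benzyloxy)benzyl]-2-[4-(benzyloxy)benzylidene]-1,4-bis[2,4-bis(benzyloxy)phenyl]-4-hydroxybutan-1-one | O=C(c1ccc(OCc2ccccc2)cc1OCc1ccccc1)/C(=C/c1ccc(OCc2ccccc2)cc1)[C@H](Cc1ccc(OCc2ccccc2)cc1)[C@@H](c1ccc(OCc2ccccc2)cc1OCc1ccccc1)O | intermediate
13 | [2,4-bis(benzyloxy)phenyl]{(2S,3S,4S,5S)-4-[4-(benzyloxy)benzyl]-5-[2,4-bis(benzyloxy)phenyl]-2-[4-(benzyloxy)phenyl]oxolan-3-yl}methanone | O=C(c1ccc(OCc2ccccc2)cc1OCc1ccccc1)[C@H]1[C@H](Cc2ccc(OCc3ccccc3)cc2)[C@@H](c2ccc(OCc3ccccc3)cc2OCc2ccccc2)O[C@@H]1c1ccc(OCc2ccccc2)cc1 | intermediate
14 | (2,4-dihydroxyphenyl)[(2S,3S,4S,5S)-5-(2,4-dihydroxyphenyl)-4-(4-hydroxybenzyl)-2-(4-hydroxyphenyl)oxolan-3-yl]methanone | O=C(c1ccc(O)cc1O)[C@H]1[C@H](Cc2ccc(O)cc2)[C@@H](c2ccc(O)cc2O)O[C@@H]1c1ccc(O)cc1 | target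

## Step count and least certain steps

Total step count: 7. Longest linear sequence: 7 (steps 1 to 7). The route is linear because both halves of the skeleton come from the same monomer 4.

**Step 3 (key step).**
- *Most likely failure.* Convergence on the meso isomer may be incomplete. The equilibrium between the diastereomers is driven only by crystallisation, and the crystallisation behaviour of a large hexabenzyl ether cannot be foreseen. Proton return to the enolate and alpha-chlorination by CuCl2 may also lower the efficiency of the coupling.
- *Fallback.* The separation of diastereomers is given up. The fallback sets out from mixture 6, which is submitted as such to the conditions of step 4. The same catalyst enantiomer should reduce every carbonyl group whose alpha carbon is (S)-configured. The meso component then gives 9, and the (2S,3S) component gives the C3 epimer of 9, the (2S,3S,4S)-hydroxy ketone F1. The mismatched (2R,3R)-diketone F2 stays behind, is separated and is returned to 6 with NaOEt. Step 5 makes C3 planar, so 9 and F1 converge and the fallback comes back to the route at 10.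

**Step 4.**
- *Most likely failure.* Discrimination between the two enantiotopic carbonyl groups may be poor. Both groups that flank each ketone are large, so the catalyst may read aryl and branched alkyl less clearly than in simple aryl ketones. The catalyst enantiomer that gives 9 is therefore chosen by trial. The electron-rich, hindered carbonyl also reacts slowly, so uncatalysed borane reduction and over-reduction can compete.
- *Fallback.* The selection is moved from a reduction to an oxidation. It sets out from 7, which NaBH4 in THF–MeOH should reduce at both carbonyl groups under Felkin–Anh control to the meso diol (1R,2R,3S,4S)-2,3-bis[4-(benzyloxy)benzyl]-1,4-bis[2,4-bis(benzyloxy)phenyl]butane-1,4-diol F3. Hydrogen-transfer oxidation with RuCl[(R,R)-TsDPEN](p-cymene) and KOtBu in acetone is a known way to desymmetrise meso benzylic diols. It should dehydrogenate the (R)-configured carbinol (C1') and leave the (S)-configured one (C5). The fallback comes back to the route at 9.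

**Step 6.**
- *Most likely failure.* Beta-hydride elimination may go toward C4–H, which would erase the only centre that cannot be corrected. Palladation at the fully substituted C3 may also be slow, so that protodesilylation back to the ketone wins.
- *Fallback.* The organopalladium elimination is replaced by a pericyclic one, whose regiochemistry follows C–H acidity and access. It sets out from 10, which PhSeCl in CH2Cl2 at −78 °C should convert into the alpha-phenylselanyl ketone F4. Oxidation with H2O2 and pyridine at 0 °C then triggers syn elimination toward the benzylic C2–H. The fallback comes back to the route at 11, which is treated with K2CO3 in MeOH as in step 6.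

**Step 7.**
- *Most likely failure.* The ring bonds O1–C2 and O1–C5 may undergo hydrogenolysis. Both are benzylic and become more labile as soon as the free phenols of rings B and C appear.
- *Fallback.* Reductive conditions are avoided altogether. It sets out from 13 and cleaves the six benzyl ethers with BCl3 and pentamethylbenzene as cation scavenger in CH2Cl2 at −78 °C, followed by a buffered quench. Any reversible ionisation at C2 or C5 recloses to the all-trans isomer. The fallback comes back to the route at 14.

## Further compounds

F1 | step 3 | (2S,3S,4S)-2,3-bis[4-(benzyloxy)benzyl]-1,4-bis[2,4-bis(benzyloxy)phenyl]-4-hydroxybutan-1-one (C3 epimer of 9) | O=C(c1ccc(OCc2ccccc2)cc1OCc1ccccc1)[C@@H](Cc1ccc(OCc2ccccc2)cc1)[C@H](Cc1ccc(OCc2ccccc2)cc1)[C@@H](c1ccc(OCc2ccccc2)cc1OCc1ccccc1)O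
F2 | step 3 | (2R,3R)-2,3-bis[4-(benzyloxy)benzyl]-1,4-bis[2,4-bis(benzyloxy)phenyl]butane-1,4-dione | O=C(c1ccc(OCc2ccccc2)cc1OCc1ccccc1)[C@H](Cc1ccc(OCc2ccccc2)cc1)[C@@H](Cc1ccc(OCc2ccccc2)cc1)C(=O)c1ccc(OCc2ccccc2)cc1OCc1ccccc1
F3 | step 4 | meso-(1R,2R,3S,4S)-2,3-bis[4-(benzyloxy)benzyl]-1,4-bis[2,4-bis(benzyloxy)phenyl]butane-1,4-diol | O[C@@H](c1ccc(OCc2ccccc2)cc1OCc1ccccc1)[C@H](Cc1ccc(OCc2ccccc2)cc1)[C@H](Cc1ccc(OCc2ccccc2)cc1)[C@@H](c1ccc(OCc2ccccc2)cc1OCc1ccccc1)O
F4 | step 6 | (3R,4S)-2,3-bis[4-(benzyloxy)benzyl]-1,4-bis[2,4-bis(benzyloxy)phenyl]-2-(phenylselanyl)-4-(trimethylsilyloxy)butan-1-one (C2 of the butanone not defined) | O=C(c1ccc(OCc2ccccc2)cc1OCc1ccccc1)C([Se]c1ccccc1)(Cc1ccc(OCc2ccccc2)cc1)[C@H](Cc1ccc(OCc2ccccc2)cc1)[C@@H](c1ccc(OCc2ccccc2)cc1OCc1ccccc1)O[Si](C)(C)C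
F0 | step 7 | none | none
A1 | alternative 1 | (S)-4-[4-(benzyloxy)benzyl]oxolan-2-one | O=C1C[C@H](Cc2ccc(OCc3ccccc3)cc2)CO1
A2 | alternative 1 | keto diol, open form of 13 with hydroxyl groups at C2 and C5 | O=C(c1ccc(OCc2ccccc2)cc1OCc1ccccc1)[C@H]([C@H](O)c1ccc(OCc2ccccc2)cc1)[C@H](Cc1ccc(OCc2ccccc2)cc1)[C@@H](c1ccc(OCc2ccccc2)cc1OCc1ccccc1)O
A3 | alternative 2 | [2,4-bis(benzyloxy)phenyl]{3-[4-(benzyloxy)benzyl]-2-[2,4-bis(benzyloxy)phenyl]cyclopropyl}methanone, aryl trans to aroyl and to benzyl, C4 configured as in 14 | O=C(c1ccc(OCc2ccccc2)cc1OCc1ccccc1)[C@@H]1[C@H](Cc2ccc(OCc3ccccc3)cc2)[C@H]1c1ccc(OCc2ccccc2)cc1OCc1ccccc1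
A4 | alternative 3 | [2,4-bis(benzyloxy)phenyl]{(2S,3R)-3-[4-(benzyloxy)phenyl]oxiran-2-yl}methanone | O=C(c1ccc(OCc2ccccc2)cc1OCc1ccccc1)[C@H]1O[C@@H]1c1ccc(OCc2ccccc2)cc1
A5 | alternative 3 | (Z)-triethylsilyl enol ether of 4 | CC[Si](CC)(CC)O/C(=C\Cc1ccc(OCc2ccccc2)cc1)c1ccc(OCc2ccccc2)cc1OCc1ccccc1
A6 | alternative 3 | 5-(triethylsilyloxy) analogue of 13, defined at C2 only | O=C(c1ccc(OCc2ccccc2)cc1OCc1ccccc1)C1C(Cc2ccc(OCc3ccccc3)cc2)C(O[Si](CC)(CC)CC)(c2ccc(OCc3ccccc3)cc2OCc2ccccc2)O[C@@H]1c1ccc(OCc2ccccc2)cc1
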